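**Numbering used throughout**

- 1: 2,4,6-trimethoxybenzaldehyde
- 2: 2,4,6-trimethoxyphenyl formate (not isolated)
- 3: 2,4,6-trimethoxyphenol (ring A cap)
- 4: syringic acid
- 5: two-ring phenol (rings A and B)
- 6: three-ring phenol (rings A to C)
- 7: four-ring phenol (rings A to D)
- 8: five-ring phenol, the undecamethyl ether of the target with the ring E C4 hydroxyl free
- 9: target

## Analysis of the target

Compound 9 (C30H22O16) is an open chain of five benzene rings held together by four diaryl ether oxygens and carrying twelve free phenolic hydroxyls. It has no stereocentre and no ring other than the arenes, so the whole problem is constitutional: the position and the direction of each ether link. The rings are lettered A (2,4,6-trihydroxyphenoxy end) to E (3,4,5-trihydroxyphenyl end); in each ring C4 is the carbon flanked by the oxygenated C3 and C5, and C1 is para to it. Every ring is then a 1,3,4,5-tetraoxygenated benzene, and every ether oxygen runs from C4 of one ring to C1 of the next. The free polyphenol is electron-rich and autoxidises readily, above all at the pyrogallol-type ring E, so the hydroxyls should stay masked until the last step. The difficulty is that each ether oxygen sits on a carbon crowded by two ortho oxygen substituents, while its partner carbon C1 lies in an electron-rich ring without any activating group, and four such bonds must be made in the same head-to-tail sense. The strategy rests on the repeat: rings B to E are four copies of one 2,6-dioxygenated phenol whose para carbon C1 carries the oxygen of the preceding ring. That unit is syringic acid 4 with its carboxyl replaced by the ether bond.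

## Retrosynthetic reasoning

**9 back to 8.** The eleven O–CH3 bonds are cut last. Methyl is the smallest mask for the crowded C3 and C5 oxygens, it is already present in the building blocks, and all eleven ethers fall to one Lewis-acid treatment that leaves diaryl ethers intact. The single free hydroxyl of 8, at C4 of ring E, is simply the end of the chain and needs no protection.

**8 back to 7 and 4.** The O–C1 bond of ring E is cut. On one side this leaves the phenol oxygen of 7, lying between two methoxy groups. On the other side it leaves a C1 that carries a carboxyl group in 4, a traceless handle that marks the only carbon where oxidative O–C coupling can become irreversible. Cutting at C4–O instead would demand an electrophilic carbon between two methoxy groups, the worst position of the ring. The forward reaction has to oxidise both phenols to phenoxyl radicals, join the chain-end oxygen to the carboxyl-bearing carbon, lose CO2 and stop after one unit.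

**7 back to 6 and 4.** The O–C1 bond of ring D is cut in the same way. The chain end of 6 has the same local structure as that of 7, so the same anodic coupling applies without any change of protecting group.

**6 back to 5 and 4.** The O–C1 bond of ring C is cut likewise. All chain ends share one local structure and one oxidation potential, so feeding several equivalents of 4 at once would give a spread of chain lengths. Taking the bonds one at a time, with the chain phenol in excess over 4, makes each of 5, 6 and 7 a defined compound that is purified before the next unit is added.

**5 back to 3 and 4.** The O–C1 bond of ring B is cut. Here the oxygen partner is the cap 3, whose para carbon bears a methoxy group and no carboxyl, so it can only become the tail of the chain. This first coupling sets the pattern that the three later ones repeat, and both of its partners are simple.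

**3 back to 1.** The ring C–OH bond of 3 is traced back to the ring C–CHO bond of 1, through formate 2. A free hydroxyl between two methoxy groups with a third methoxy para cannot be reached cleanly by selective methylation, whereas peroxide-induced aryl migration of an electron-rich benzaldehyde is dependable. Aldehyde 1 and acid 4 are bought.

## Alternatives that were turned down

Alternative 1: Ring C is built last by cutting its C2–C3 and C1–C6 bonds. This leaves a 4-aryloxy-3-ethoxycyclobutenone A2, with rings D and E on the C4 oxygen, and an aryl ethynyl ether A3 carrying rings A and B. On heating, A2 should open to a vinylketene, add to the alkyne of A3 in a [2+2] sense, reopen and close by 6π electrocyclisation to give pentamer A1, whose ring C bears one hydroxyl and one ethoxy group.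
- For: the mechanism dictates the oxygen pattern of ring C, the union is convergent, and the number of rings is fixed by the two halves. On that last point it is stronger than the chosen route, which must hold each anodic addition at one unit and separate whatever over-runs.
- Against: the annulation forms no ether bond. The A–B and D–E ethers still need hindered diaryl ether couplings; the crowded A–B phenol must be converted into an ethynyl ether and the D–E phenol into an aryloxyketene precursor. Aryl ynol ethers are weaker ketene partners than alkyl or silyl ones, and A2 is sensitive to heat and base.
- Comparison: well over ten steps against six. The chosen strategy offers one bond-forming reaction for all four ethers from two cheap building blocks.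

Alternative 2: All ten C3–O and C5–O bonds are cut back to C–Br, giving decabromide A5. Its ether skeleton would be assembled stepwise by SNAr of 2,6-dibromophenoxides on fluoroarenes activated by a para group that is afterwards turned into the next phenol. The key step treats A5 with NaOMe and CuBr (monovalent copper) to exchange all ten bromines and give the dodecamethyl ether A4.
- For: SNAr ether formation is reliable and gives an exact chain length, and copper-mediated methoxylation of aryl bromides is well established on simple substrates. On the reliability of the ether-forming steps it is stronger.
- Against: ten exchanges must all succeed on one molecule, each at a crowded carbon ortho to a diaryl ether oxygen. Reductive loss of bromine accompanies such exchanges, and every defective site gives a product that differs from A4 only by H in place of OMe, harder to remove than a homologue differing by a whole ring. Methoxide at the required temperature may also cleave diaryl ethers, and 2,6-dibromophenoxides are poor nucleophiles, so the assembly is long.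
- Comparison: the chosen route brings every ring oxygen in with the building blocks and makes no peripheral C–O bond at all.

Alternative 3: Ring D is cut at C2–C3 and C5–C6 into dimethyl 3-aryloxyglutaconate A7 (aryl = rings A to C) and dimethyl aryloxymalonate A8 (aryl = ring E). A double Claisen condensation with NaOMe, followed by enolisation, should close ring D and give A6, a 3,5-dihydroxy-2,6-diester.
- For: both ether oxygens of ring D are attached to non-aromatic carbons beforehand, by easy reactions even for hindered phenols, and chain length is exact. On the ease of those two C–O bonds it is stronger than the chosen route.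
- Against: A8 has an acidic C–H between its esters and is deprotonated by NaOMe, which deactivates it as a double acyl donor, so the ring closure itself is doubtful. A6 carries two ester carbons the target lacks, to be removed by hydrolysis and double decarboxylation. Only two of the four ether links are addressed, because the A–B–C trimer in A7 still needs two hindered diaryl ether couplings.
- Comparison: the chosen route needs no superfluous carbon apart from the carboxyl lost in the coupling itself and treats all four links alike.

Key step: step 2

Remark on the chemistry: 1 and 4 are taken as commercial. Equivalents, charge and potential in steps 2 to 5 are design values. In each of these steps the chain phenol is used in excess over 4 and the unreacted part is recovered; the same anodic coupling that step 2 establishes is repeated in steps 3 to 5.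

## Route

Step 1
Reactants: 1 2,4,6-trimethoxybenzaldehyde
Product: 3 2,4,6-trimethoxyphenol, via 2,4,6-trimethoxyphenyl formate 2 (not isolated)
Conditions: 30% aq. H2O2 (1.3 equiv), H2SO4 (cat.), MeOH, rt; aqueous work-up
Reagents that add atoms: hydrogen peroxide, OO
Why: Acid-catalysed Baeyer–Villiger (Dakin-type) oxidation; the very electron-rich aryl group migrates in preference to hydride to give formate 2, which is methanolysed in the same flask to phenol 3.

Step 2
Reactants: 3 2,4,6-trimethoxyphenol; 4 syringic acid (4-hydroxy-3,5-dimethoxybenzoic acid)
Product: 5 2,6-dimethoxy-4-(2,4,6-trimethoxyphenoxy)phenol (two-ring phenol)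
Conditions: graphite anode, Pt cathode, undivided cell, anode potential held at the first phenol wave (ca. 1 mA cm−2), MeCN/aq. NaOAc–AcOH buffer (pH 5) 2:1, 20 °C, Ar; 3 (3 equiv) in the cell, 4 (1 equiv) in the same medium by syringe pump, ca. 2 F per mol of 4; aq. NaHCO3 wash; chromatography on silica gel, excess 3 recovered
Reagents that add atoms: none
Why: Proposed new method: at the graphite anode both phenols lose an electron and a proton to give phenoxyl radicals; the radical from 3 has methoxy groups on both ortho carbons and on the para carbon, so its oxygen is the only site where a lasting bond can form, while the radical from 4 carries spin density at C1, the carboxyl-bearing carbon. Coupling of that oxygen with that C1 gives a 4-aryloxy-4-carboxylatocyclohexa-2,5-dienone, which expels CO2 and rearomatises to the 2,6-dimethoxyphenol end of 5, and this lays down the O–C1 bond of ring B. The closest known reaction type is the oxidative decarboxylative polymerisation of 4 (enzymatic, aerobic copper–amine or anodic) to poly(2,6-dimethoxy-1,4-phenylene oxide); new here are the para-capped partner 3 and the stop after a single unit. No ring closes and no stereocentre is created. The head-to-tail sense needs no directing group: coupling at a para carbon that bears OMe gives only a quinone ketal that falls apart again, whereas coupling at the carboxyl-bearing carbon is made irreversible by decarboxylation, and 3 must become the tail because it has no carboxyl to lose. Cross-coupling over self-coupling of 4, and single over double addition, are both secured by proportion: 3 is kept in threefold excess and 4 is fed slowly, so a syringate radical should meet a radical of 3 far more often than one of 4 or of 5, and carboxyl-tailed by-products go into the NaHCO3 wash. The potential is held below that of fully methylated rings and of the carboxylate, so only free phenols are oxidised.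

Step 3
Reactants: 5 two-ring phenol; 4 syringic acid
Product: 6 4-[3,5-dimethoxy-4-(2,4,6-trimethoxyphenoxy)phenoxy]-2,6-dimethoxyphenol (three-ring phenol)
Conditions: as step 2: graphite anode, Pt cathode, undivided cell, first phenol wave, MeCN/aq. NaOAc–AcOH buffer (pH 5) 2:1, 20 °C, Ar; 5 (3 equiv) in the cell, 4 (1 equiv) by syringe pump, ca. 2 F per mol of 4; aq. NaHCO3 wash; chromatography on silica gel, excess 5 recovered
Reagents that add atoms: none
Why: Proposed new method: the chain-end phenoxyl radical of 5 has methoxy on both ortho carbons and aryloxy on the para carbon, so it can bond lastingly only through oxygen; attack on C1 of the syringate radical, loss of CO2 and rearomatisation form the O–C1 bond of ring C. The closest known reaction type is the propagation step of the oxidative decarboxylative polymerisation of 4 to poly(2,6-dimethoxy-1,4-phenylene oxide), in which such a chain end adds one syringate unit; the excess of 5 and the slow feed of 4 are what should hold the reaction at one addition.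

Step 4
Reactants: 6 three-ring phenol; 4 syringic acid
Product: 7 4-{4-[3,5-dimethoxy-4-(2,4,6-trimethoxyphenoxy)phenoxy]-3,5-dimethoxyphenoxy}-2,6-dimethoxyphenol (four-ring phenol)
Conditions: as step 2, with MeCN/aq. NaOAc–AcOH buffer (pH 5) 3:1 for solubility, 20 °C, Ar; 6 (2.5 equiv) in the cell, 4 (1 equiv) by syringe pump, ca. 2 F per mol of 4; aq. NaHCO3 wash; chromatography on silica gel, excess 6 recovered
Reagents that add atoms: none
Why: Proposed new method: the chain end of 6 is the same 4-aryloxy-2,6-dimethoxyphenol as that of 5, so its anodically formed phenoxyl radical should again couple through oxygen to the carboxyl-bearing C1 of the syringate radical, and decarboxylation with rearomatisation forms the O–C1 bond of ring D. The closest known reaction type is the propagation step of the oxidative decarboxylative polymerisation of 4 to poly(2,6-dimethoxy-1,4-phenylene oxide); the single addition relies on the excess of 6 over slowly fed 4.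

Step 5
Reactants: 7 four-ring phenol; 4 syringic acid
Product: 8 4-(4-{4-[3,5-dimethoxy-4-(2,4,6-trimethoxyphenoxy)phenoxy]-3,5-dimethoxyphenoxy}-3,5-dimethoxyphenoxy)-2,6-dimethoxyphenol (five-ring phenol, the undecamethyl ether of 9 with the ring E C4 hydroxyl free)
Conditions: as step 2, with MeCN/aq. NaOAc–AcOH buffer (pH 5) 3:1, 20 °C, Ar; 7 (2 equiv) in the cell, 4 (1 equiv) by syringe pump, ca. 2 F per mol of 4; aq. NaHCO3 wash; chromatography (silica gel, then reversed phase), excess 7 recovered
Reagents that add atoms: none
Why: Proposed new method: anodic oxidation gives the chain-end phenoxyl radical of 7, blocked at both ortho carbons by methoxy and at the para carbon by aryloxy, which should couple through oxygen to C1 of the syringate radical; the resulting 4-aryloxy-4-carboxylatocyclohexadienone loses CO2 and rearomatises, forming the O–C1 bond of ring E and the free C4 hydroxyl of 8. The closest known reaction type is the propagation step of the oxidative decarboxylative polymerisation of 4 to poly(2,6-dimethoxy-1,4-phenylene oxide); the excess of 7 and the slow feed of 4 are meant to stop growth at five rings.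

Step 6
Reactants: 8 five-ring phenol
Product: 9 5-[4-[4-[4-(2,4,6-trihydroxyphenoxy)-3,5-dihydroxyphenoxy]-3,5-dihydroxyphenoxy]-3,5-dihydroxyphenoxy]benzene-1,2,3-triol (target)
Conditions: BBr3 (ca. 20 equiv), CH2Cl2, −78 °C to rt, Ar; H2O quench at 0 °C; EtOAc extraction; Sephadex LH-20 (degassed MeOH)
Reagents that add atoms: none
Why: Lewis-acid cleavage of aryl methyl ethers by BBr3 (bromide attacks the methyl carbon of the boron-complexed ether); diaryl ether bonds have no such sp3 carbon and should survive, and hydrolysis of the aryl borates releases all twelve hydroxyls.

## Compound list

1 | 2,4,6-trimethoxybenzaldehyde | COc1cc(OC)c(C=O)c(OC)c1 | starting material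
2 | 2,4,6-trimethoxyphenyl formate | COc1cc(OC)c(OC=O)c(OC)c1 | intermediate
3 | 2,4,6-trimethoxyphenol | COc1cc(OC)c(O)c(OC)c1 | intermediate
4 | syringic acid (4-hydroxy-3,5-dimethoxybenzoic acid) | COc1cc(C(=O)O)cc(OC)c1O | starting material
5 | 2,6-dimethoxy-4-(2,4,6-trimethoxyphenoxy)phenol (two-ring phenol) | COc1cc(OC)c(Oc2cc(OC)c(O)c(OC)c2)c(OC)c1 | intermediate
6 | 4-[3,5-dimethoxy-4-(2,4,6-trimethoxyphenoxy)phenoxy]-2,6-dimethoxyphenol (three-ring phenol) | COc1cc(OC)c(Oc2cc(OC)c(Oc3cc(OC)c(O)c(OC)c3)c(OC)c2)c(OC)c1 | intermediate
7 | 4-{4-[3,5-dimethoxy-4-(2,4,6-trimethoxyphenoxy)phenoxy]-3,5-dimethoxyphenoxy}-2,6-dimethoxyphenol (four-ring phenol) | COc1cc(OC)c(Oc2cc(OC)c(Oc3cc(OC)c(Oc4cc(OC)c(O)c(OC)c4)c(OC)c3)c(OC)c2)c(OC)c1 | intermediate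
8 | five-ring phenol, undecamethyl ether of 9 with free ring E C4 hydroxyl | COc1cc(OC)c(Oc2cc(OC)c(Oc3cc(OC)c(Oc4cc(OC)c(Oc5cc(OC)c(O)c(OC)c5)c(OC)c4)c(OC)c3)c(OC)c2)c(OC)c1 | intermediate
9 | 5-[4-[4-[4-(2,4,6-trihydroxyphenoxy)-3,5-dihydroxyphenoxy]-3,5-dihydroxyphenoxy]-3,5-dihydroxyphenoxy]benzene-1,2,3-triol | Oc1cc(O)c(Oc2cc(O)c(Oc3cc(O)c(Oc4cc(O)c(Oc5cc(O)c(O)c(O)c5)c(O)c4)c(O)c3)c(O)c2)c(O)c1 | target

Total step count: 6. Longest linear sequence: 6 steps (1 to 3 to 5 to 6 to 7 to 8 to 9).

## Least certain steps

**Step 2 (key step, proposed new method).** Three processes threaten it. A second electron transfer from the radical of 3, followed by hydrolysis in the aqueous medium, would strip the para-methoxy carbon and turn the cap into a quinone; this is most likely here because 3 is the most easily oxidised phenol of the whole route. Self-initiation by 4 would divert the monomer into carboxyl-tailed chains. Over-addition, in which freshly formed 5 takes up a second unit, cannot be excluded because 5 and 3 are oxidised at nearly the same potential and only the excess of 3 discriminates between them.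

Fallback, by known chemistry, setting out from 3 and coming back to the route at 5: commercial 4-bromo-2,6-dimethoxyphenol F1 is benzylated (BnBr, K2CO3, DMF) to 2-(benzyloxy)-5-bromo-1,3-dimethoxybenzene F2. Ullmann ether coupling of 3 with F2 (CuI cat., picolinic acid, K3PO4, DMSO, 90–110 °C) should give the two-ring benzyl ether F3, and hydrogenolysis (H2, Pd/C, EtOAc) then gives 5 with an exact ring count.

**Step 3 (proposed new method).** Reversible oxygen-to-para coupling between two chain-end radicals of 5 gives a quinone ketal that can break on either side, which would shuffle ring units between chains and erode the defined length even when only one equivalent of 4 is fed. Over-addition and self-coupling of 4 threaten as in step 2.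

Fallback, by known chemistry, setting out from 5 and coming back at 6: Ullmann coupling of 5 with bromide F2 (CuI cat., picolinic acid, K3PO4, DMSO, 90–110 °C) should give the three-ring benzyl ether F4, and hydrogenolysis (H2, Pd/C, EtOAc) gives 6.

**Step 4 (proposed new method).** Besides redistribution and over-addition, adsorption of the growing oligomers on graphite may passivate the anode, so that the potential has to be raised and selectivity for the free phenol over the methylated rings is lost. The smaller excess of the more valuable phenol 6 also weakens the statistical control.

Fallback, by known chemistry, setting out from 6 and coming back at 7: Ullmann coupling of 6 with bromide F2 under the same conditions should give the four-ring benzyl ether F5, and hydrogenolysis gives 7.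

**Step 5 (proposed new method).** The chain is now long enough that poor solubility in the aqueous electrolyte may slow the coupling relative to self-coupling of 4. Separation of 8 from unreacted 7 and from over-grown material also becomes harder, because neighbouring homologues differ by a proportionally smaller increment.

Fallback, by known chemistry, setting out from 7 and coming back at 8: Ullmann coupling of 7 with bromide F2 under the same conditions should give the five-ring benzyl ether F6, and hydrogenolysis gives 8.

**Step 6.** Cleavage of eleven ethers may stop short, because partly cleaved boron aryloxides can precipitate from CH2Cl2. The free dodecaphenol may also degrade oxidatively during isolation.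

Fallback, setting out from 8 and returning at 9: the crude BBr3 demethylation product is acetylated at once (Ac2O, pyridine, DMAP cat.) to the dodecaacetate F7. This should be air-stable and separable on silica gel from under-demethylated material. Pure F7 is then cleaved by acid-catalysed methanolysis (HCl cat., degassed MeOH, 40 °C) and evaporated to give 9 without chromatography of the free polyphenol.

## Further compounds

F1 | step 2 | 4-bromo-2,6-dimethoxyphenol | COc1cc(Br)cc(OC)c1O
F2 | step 2 | 2-(benzyloxy)-5-bromo-1,3-dimethoxybenzene | COc1cc(Br)cc(OC)c1OCc1ccccc1
F3 | step 2 | benzyl ether of 5 (two-ring benzyl ether) | COc1cc(OC)c(Oc2cc(OC)c(OCc3ccccc3)c(OC)c2)c(OC)c1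
F4 | step 3 | benzyl ether of 6 (three-ring benzyl ether) | COc1cc(OC)c(Oc2cc(OC)c(Oc3cc(OC)c(OCc4ccccc4)c(OC)c3)c(OC)c2)c(OC)c1
F5 | step 4 | benzyl ether of 7 (four-ring benzyl ether) | COc1cc(OC)c(Oc2cc(OC)c(Oc3cc(OC)c(Oc4cc(OC)c(OCc5ccccc5)c(OC)c4)c(OC)c3)c(OC)c2)c(OC)c1
F6 | step 5 | benzyl ether of 8 (five-ring benzyl ether) | COc1cc(OC)c(Oc2cc(OC)c(Oc3cc(OC)c(Oc4cc(OC)c(Oc5cc(OC)c(OCc6ccccc6)c(OC)c5)c(OC)c4)c(OC)c3)c(OC)c2)c(OC)c1
F7 | step 6 | dodecaacetate of 9 | CC(=O)Oc1cc(OC(C)=O)c(Oc2cc(OC(C)=O)c(Oc3cc(OC(C)=O)c(Oc4cc(OC(C)=O)c(Oc5cc(OC(C)=O)c(OC(C)=O)c(OC(C)=O)c5)c(OC(C)=O)c4)c(OC(C)=O)c3)c(OC(C)=O)c2)c(OC(C)=O)c1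
A1 | alternative 1 | protected pentamer with ring C bearing one hydroxyl and one ethoxy group | COc1cc(OC)c(Oc2cc(OC)c(Oc3cc(O)c(Oc4cc(OC)c(Oc5cc(OC)c(OC)c(OC)c5)c(OC)c4)c(OCC)c3)c(OC)c2)c(OC)c1
A2 | alternative 1 | 3-ethoxy-4-[3,5-dimethoxy-4-(3,4,5-trimethoxyphenoxy)phenoxy]cyclobut-2-en-1-one | CCOC1=CC(=O)C1Oc1cc(OC)c(Oc2cc(OC)c(OC)c(OC)c2)c(OC)c1
A3 | alternative 1 | 2-(ethynyloxy)-1,3-dimethoxy-5-(2,4,6-trimethoxyphenoxy)benzene | C#COc1c(OC)cc(Oc2c(OC)cc(OC)cc2OC)cc1OC
A4 | alternative 2 | dodecamethyl ether of 9 | COc1cc(OC)c(Oc2cc(OC)c(Oc3cc(OC)c(Oc4cc(OC)c(Oc5cc(OC)c(OC)c(OC)c5)c(OC)c4)c(OC)c3)c(OC)c2)c(OC)c1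
A5 | alternative 2 | decabromo pentamer with methoxy at ring A C1 and ring E C4 | COc1cc(Br)c(Oc2cc(Br)c(Oc3cc(Br)c(Oc4cc(Br)c(Oc5cc(Br)c(OC)c(Br)c5)c(Br)c4)c(Br)c3)c(Br)c2)c(Br)c1
A6 | alternative 3 | pentamer with ring D as 3,5-dihydroxy-2,6-bis(methoxycarbonyl) ring | COc1cc(OC)c(Oc2cc(OC)c(Oc3cc(OC)c(Oc4c(C(=O)OC)c(O)c(Oc5cc(OC)c(OC)c(OC)c5)c(O)c4C(=O)OC)c(OC)c3)c(OC)c2)c(OC)c1
A7 | alternative 3 | dimethyl 3-aryloxyglutaconate carrying rings A to C | COC(=O)CC(=CC(=O)OC)Oc1c(OC)cc(Oc2c(OC)cc(Oc3c(OC)cc(OC)cc3OC)cc2OC)cc1OC
A8 | alternative 3 | dimethyl 2-(3,4,5-trimethoxyphenoxy)malonate | COC(=O)C(Oc1cc(OC)c(OC)c(OC)c1)C(=O)OC
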